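**Retrosynthetic overview**

1. Praesorether G 22 comes from sixfold BCl3 de-isopropylation of 21, which comes from C5 formylation of both rings A by carbonate-directed magnesiation, after oxidation of the two C4–B bonds of bis(boronate) 16 to C4–OH.
2. Key disconnection: the two ring A C4–B bonds, made together by iridium-catalysed C–H borylation of diester 14. The strategy rests on ring A C4–H (para to the ester carbon C1, between C3–H and C5–H), the only aromatic C–H of the pentamer whose two neighbouring ring carbons both carry hydrogen; the ring B and ring C C–H bonds each lie between two substituents.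
3. 14 comes from bis-phenol 12 by double SNAr on methyl 2-fluoro-6-methylbenzoate 13 (two ring A C6–O bonds); 12 comes from trimer 9 by twofold ring B formylation and Dakin oxidation.
4. 9 comes from two ring B aryllithiums 7 added to ring C dialdehyde 6, then ionic hydrogenation (two CH2 bridges); 6 and 7 are both made from orcinol diisopropyl ether 3.
5. No ring is formed in the route: the five benzene rings are bought (three orcinol, two fluoro ester) and joined in the order ring C + two rings B, then two rings A.

Key step: step 9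

Assumption: ring A is numbered C1 (CO2Me), C2 (CH3), C3 (H), C4 (OH), C5 (CHO), C6 (O to ring B); rings B are the two outer core rings and ring C the central one; diol 8 is carried on as its meso/racemic mixture because both carbinol carbons become CH2 in step 5, and the target has no stereocentre.

**Route**

Step 1
Reactants: 1 orcinol (5-methylbenzene-1,3-diol); 2 2-bromopropane (3 equiv)
Product: 3 1,3-diisopropoxy-5-methylbenzene
Conditions: K2CO3, DMF, 70 °C, sealed vessel
Reagents that add atoms: none
Why: Williamson ether synthesis, in which both phenoxides are O-alkylated by the secondary bromide in a polar aprotic solvent; isopropyl is chosen because BCl3 removes it at the end without touching methyl esters.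

Step 2
Reactants: 3 1,3-diisopropoxy-5-methylbenzene
Product: 4 2,4-dibromo-1,5-diisopropoxy-3-methylbenzene
Conditions: NBS (2.05 equiv), MeCN, 0 → 25 °C
Reagents that add atoms: N-bromosuccinimide, O=C1CCC(=O)N1Br
Why: Electrophilic aromatic bromination, in which the two positions ortho to one isopropoxy group and para to the other (flanking the methyl group) should react before the hindered position between the two isopropoxy groups.

Step 3
Reactants: 4 2,4-dibromo-1,5-diisopropoxy-3-methylbenzene
Product: 6 4,6-diisopropoxy-2-methylbenzene-1,3-dicarbaldehyde, via dilithioarene 5 (not isolated)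
Conditions: t-BuLi (4.4 equiv), THF, −78 °C; DMF, −78 → 0 °C; then H2O
Reagents that add atoms: N,N-dimethylformamide, CN(C)C=O
Why: Double bromine–lithium exchange followed by formylation of the aryllithium with DMF; the two bromides are meta to each other, so no aryne can form, and each C–Li bond is stabilised by an ortho isopropoxy group.

Step 4
Reactants: 3 1,3-diisopropoxy-5-methylbenzene (2.4 equiv); 6 4,6-diisopropoxy-2-methylbenzene-1,3-dicarbaldehyde
Product: 8 (4,6-diisopropoxy-2-methyl-1,3-phenylene)bis[(2,6-diisopropoxy-4-methylphenyl)methanol], via aryllithium 7 (not isolated)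
Conditions: n-BuLi, THF, 0 → 25 °C; then 6, −78 → 0 °C; then H2O
Reagents that add atoms: none
Why: Directed ortho-lithiation at the C–H between the two isopropoxy groups followed by 1,2-addition to both non-enolisable aldehydes; the two carbinol stereocentres form without control and are removed in step 5.

Step 5
Reactants: 8 bis-carbinol
Product: 9 1,5-diisopropoxy-3-methyl-2,4-bis(2,6-diisopropoxy-4-methylbenzyl)benzene
Conditions: Et3SiH (6 equiv), CF3CO2H, CH2Cl2, 0 °C
Reagents that add atoms: none
Why: Ionic hydrogenation, in which each doubly benzylic alcohol ionises to a diarylmethyl cation stabilised by ortho and para alkoxy groups and is reduced by hydride from the silane, while aryl isopropyl ethers should survive cold trifluoroacetic acid.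

Step 6
Reactants: 9 tris-orcinol hexaisopropyl ether
Product: 10 3,3'-[(4,6-diisopropoxy-2-methyl-1,3-phenylene)bis(methylene)]bis(2,4-diisopropoxy-6-methylbenzaldehyde)
Conditions: POCl3 (6 equiv), DMF, 0 → 65 °C; aq. NaOAc work-up
Reagents that add atoms: N,N-dimethylformamide, CN(C)C=O
Why: Vilsmeier–Haack formylation, in which the chloroiminium ion attacks each ring B at a C–H para to one isopropoxy group and ortho to the other (the two such sites of a ring B are equivalent), the first formyl group deactivates its ring, and the single ring C C–H is shielded between two isopropoxy groups.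

Step 7
Reactants: 10 bis-aldehyde
Product: 12 3,3'-[(4,6-diisopropoxy-2-methyl-1,3-phenylene)bis(methylene)]bis(2,4-diisopropoxy-6-methylphenol), via bis(aryl formate) 11 (not isolated)
Conditions: mCPBA (2.4 equiv), NaHCO3, CH2Cl2, 0 °C; then K2CO3, MeOH, 25 °C, argon
Reagents that add atoms: 3-chloroperoxybenzoic acid, OOC(=O)c1cccc(Cl)c1
Why: Dakin-type Baeyer–Villiger oxidation, in which the aryl group bearing ortho and para alkoxy donors migrates in the Criegee intermediate to give the aryl formate, which methanolysis converts into the phenol.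

Step 8
Reactants: 12 bis-phenol; 13 methyl 2-fluoro-6-methylbenzoate (4 equiv)
Product: 14 deoxy-deformyl pentamer hexaisopropyl ether (each phenol oxygen of 12 bonded to C6 of a methyl 2-methylbenzoate ring A)
Conditions: Cs2CO3, DMSO, 120 °C, argon
Reagents that add atoms: none
Why: Nucleophilic aromatic substitution by addition–elimination, in which the cesium phenoxides attack the C–F carbon ortho to the ester, whose carbonyl group stabilises the Meisenheimer intermediate; the hindered phenoxides and the modest activation are the reason for the high temperature.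

Step 9
Reactants: 14 deoxy-deformyl pentamer hexaisopropyl ether; 15 bis(pinacolato)diboron (3 equiv)
Product: 16 bis(aryl boronate) (14 with a pinacolboryl group at C4 of each ring A)
Conditions: [Ir(OMe)(cod)]2 (5 mol %), 4,4'-di-tert-butyl-2,2'-bipyridine (10 mol %), THF, 80 °C, sealed, argon
Reagents that add atoms: none
Why: The precatalyst, the bipyridine and B2pin2 should form a trivalent iridium tris(boryl) complex, which cleaves an aromatic C–H bond by oxidative addition to a pentavalent iridium aryl hydride and releases the aryl boronate by C–B reductive elimination; the closest known reaction type is the sterically controlled iridium-catalysed aromatic C–H borylation. No ring is closed and no stereocentre is formed. The step needs one site per ring A out of nine aromatic C–H bonds and no benzylic or alkyl borylation. The bulky catalyst avoids C–H bonds next to a substituent: ring A C3–H lies beside the C2 methyl, ring A C5–H beside the aryloxy oxygen, each ring B C–H between methyl and isopropoxy, and the ring C C–H between two isopropoxy groups, whereas ring A C4–H has C3–H and C5–H as neighbours. Neither ester has an ortho C–H left to direct the catalyst, and sp3 C–H bonds react far more slowly than an unhindered aryl C–H under these conditions.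

Step 10
Reactants: 16 bis(aryl boronate)
Product: 17 ring A bis-phenol (14 with OH at C4 of each ring A)
Conditions: NaBO3·4H2O (6 equiv), THF/H2O 1:1, 25 °C
Reagents that add atoms: sodium perborate, [Na+].[O-]OB=O
Why: Oxidation of an aryl boronate to a phenol, in which hydroperoxide adds to boron, the aryl group migrates from boron to oxygen and the borate ester is hydrolysed, under conditions mild enough for the methyl esters and the electron-rich rings.

Step 11
Reactants: 17 ring A bis-phenol
Product: 18 bis(tert-butyl carbonate) of 17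
Conditions: Boc2O (2.6 equiv), DMAP (cat.), Et3N, CH2Cl2, 25 °C
Reagents that add atoms: di-tert-butyl dicarbonate, CC(C)(C)OC(=O)OC(=O)OC(C)(C)C
Why: DMAP-catalysed acylation of the two phenols to aryl tert-butyl carbonates, which are coordinating and acidifying directing groups for step 12 and are inert to the hindered amide base.

Step 12
Reactants: 18 bis(tert-butyl carbonate)
Product: 21 Praesorether G hexaisopropyl ether, via bis(arylmagnesium chloride) 19 (not isolated), via bis(carbonate) dialdehyde 20 (not isolated)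
Conditions: TMPMgCl·LiCl (TMP = 2,2,6,6-tetramethylpiperidide, 3 equiv), THF, −20 → 0 °C; DMF, 0 → 25 °C; aq. NH4Cl; then K2CO3, MeOH, 25 °C
Reagents that add atoms: N,N-dimethylformamide, CN(C)C=O
Why: Directed ortho-magnesiation with a mixed magnesium–lithium amide and formylation with DMF, in which the carbonate carbonyl oxygen delivers the base to C5, the only ring A C–H flanked by two oxygen substituents and so the most acidic, the base does not add to esters or carbonates, and methanolysis of the carbonates then frees the phenols.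

Step 13
Reactants: 21 Praesorether G hexaisopropyl ether
Product: 22 Praesorether G
Conditions: BCl3 (15 equiv), CH2Cl2, −78 → 0 °C; then MeOH, H2O
Reagents that add atoms: none
Why: Lewis acid dealkylation of aryl isopropyl ethers, in which BCl3 binds each ether oxygen and chloride removes the secondary alkyl group as 2-chloropropane, which should leave methyl esters, diaryl ethers, the methylene bridges and the aldehydes intact at or below 0 °C.

**Compound list**

1 | orcinol (5-methylbenzene-1,3-diol) | Cc1cc(O)cc(O)c1 | starting material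
2 | 2-bromopropane | CC(C)Br | starting material
3 | 1,3-diisopropoxy-5-methylbenzene | Cc1cc(OC(C)C)cc(OC(C)C)c1 | intermediate
4 | 2,4-dibromo-1,5-diisopropoxy-3-methylbenzene | Cc1c(Br)c(OC(C)C)cc(OC(C)C)c1Br | intermediate
5 | (4,6-diisopropoxy-2-methyl-1,3-phenylene)dilithium, formed in the flask | [Li]c1c(C)c([Li])c(OC(C)C)cc1OC(C)C | intermediate
6 | 4,6-diisopropoxy-2-methylbenzene-1,3-dicarbaldehyde (ring C dialdehyde) | Cc1c(C=O)c(OC(C)C)cc(OC(C)C)c1C=O | intermediate
7 | (2,6-diisopropoxy-4-methylphenyl)lithium, formed in the flask | [Li]c1c(OC(C)C)cc(C)cc1OC(C)C | intermediate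
8 | (4,6-diisopropoxy-2-methyl-1,3-phenylene)bis[(2,6-diisopropoxy-4-methylphenyl)methanol], meso and racemic mixture | Cc1cc(OC(C)C)c(C(O)c2c(C)c(C(O)c3c(OC(C)C)cc(C)cc3OC(C)C)c(OC(C)C)cc2OC(C)C)c(OC(C)C)c1 | intermediate
9 | 1,5-diisopropoxy-3-methyl-2,4-bis(2,6-diisopropoxy-4-methylbenzyl)benzene (tris-orcinol hexaisopropyl ether) | Cc1cc(OC(C)C)c(Cc2c(C)c(Cc3c(OC(C)C)cc(C)cc3OC(C)C)c(OC(C)C)cc2OC(C)C)c(OC(C)C)c1 | intermediate
10 | 3,3'-[(4,6-diisopropoxy-2-methyl-1,3-phenylene)bis(methylene)]bis(2,4-diisopropoxy-6-methylbenzaldehyde) | Cc1cc(OC(C)C)c(Cc2c(C)c(Cc3c(OC(C)C)cc(C)c(C=O)c3OC(C)C)c(OC(C)C)cc2OC(C)C)c(OC(C)C)c1C=O | intermediate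
11 | bis(aryl formate) of 12, formed in the flask | Cc1cc(OC(C)C)c(Cc2c(C)c(Cc3c(OC(C)C)cc(C)c(OC=O)c3OC(C)C)c(OC(C)C)cc2OC(C)C)c(OC(C)C)c1OC=O | intermediate
12 | 3,3'-[(4,6-diisopropoxy-2-methyl-1,3-phenylene)bis(methylene)]bis(2,4-diisopropoxy-6-methylphenol) | Cc1cc(OC(C)C)c(Cc2c(C)c(Cc3c(OC(C)C)cc(C)c(O)c3OC(C)C)c(OC(C)C)cc2OC(C)C)c(OC(C)C)c1O | intermediate
13 | methyl 2-fluoro-6-methylbenzoate | COC(=O)c1c(C)cccc1F | starting material
14 | deoxy-deformyl pentamer hexaisopropyl ether (12 with each phenol oxygen bonded to C6 of a methyl 2-methylbenzoate ring A) | COC(=O)c1c(C)cccc1Oc1c(C)cc(OC(C)C)c(Cc2c(OC(C)C)cc(OC(C)C)c(Cc3c(OC(C)C)cc(C)c(Oc4cccc(C)c4C(=O)OC)c3OC(C)C)c2C)c1OC(C)C | intermediate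
15 | bis(pinacolato)diboron | CC1(C)OB(OC1(C)C)B1OC(C)(C)C(C)(C)O1 | starting material
16 | bis(aryl boronate): 14 with a 4,4,5,5-tetramethyl-1,3,2-dioxaborolan-2-yl group at C4 of each ring A | COC(=O)c1c(C)cc(B2OC(C)(C)C(C)(C)O2)cc1Oc1c(C)cc(OC(C)C)c(Cc2c(OC(C)C)cc(OC(C)C)c(Cc3c(OC(C)C)cc(C)c(Oc4cc(B5OC(C)(C)C(C)(C)O5)cc(C)c4C(=O)OC)c3OC(C)C)c2C)c1OC(C)C | intermediate
17 | ring A bis-phenol: 14 with OH at C4 of each ring A | COC(=O)c1c(C)cc(O)cc1Oc1c(C)cc(OC(C)C)c(Cc2c(OC(C)C)cc(OC(C)C)c(Cc3c(OC(C)C)cc(C)c(Oc4cc(O)cc(C)c4C(=O)OC)c3OC(C)C)c2C)c1OC(C)C | intermediate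
18 | bis(tert-butyl carbonate) of 17 | COC(=O)c1c(C)cc(OC(=O)OC(C)(C)C)cc1Oc1c(C)cc(OC(C)C)c(Cc2c(OC(C)C)cc(OC(C)C)c(Cc3c(OC(C)C)cc(C)c(Oc4cc(OC(=O)OC(C)(C)C)cc(C)c4C(=O)OC)c3OC(C)C)c2C)c1OC(C)C | intermediate
19 | 18 magnesiated at C5 of both rings A (bis(arylmagnesium chloride)), formed in the flask | COC(=O)c1c(C)cc(OC(=O)OC(C)(C)C)c([Mg]Cl)c1Oc1c(C)cc(OC(C)C)c(Cc2c(OC(C)C)cc(OC(C)C)c(Cc3c(OC(C)C)cc(C)c(Oc4c([Mg]Cl)c(OC(=O)OC(C)(C)C)cc(C)c4C(=O)OC)c3OC(C)C)c2C)c1OC(C)C | intermediate
20 | 18 with a formyl group at C5 of both rings A, formed in the flask | COC(=O)c1c(C)cc(OC(=O)OC(C)(C)C)c(C=O)c1Oc1c(C)cc(OC(C)C)c(Cc2c(OC(C)C)cc(OC(C)C)c(Cc3c(OC(C)C)cc(C)c(Oc4c(C=O)c(OC(=O)OC(C)(C)C)cc(C)c4C(=O)OC)c3OC(C)C)c2C)c1OC(C)C | intermediate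
21 | Praesorether G hexaisopropyl ether (rings A complete; the six core phenols of rings B and C as isopropyl ethers) | COC(=O)c1c(C)cc(O)c(C=O)c1Oc1c(C)cc(OC(C)C)c(Cc2c(OC(C)C)cc(OC(C)C)c(Cc3c(OC(C)C)cc(C)c(Oc4c(C=O)c(O)cc(C)c4C(=O)OC)c3OC(C)C)c2C)c1OC(C)C | intermediate
22 | Praesorether G | COC(=O)c1c(C)cc(O)c(C=O)c1Oc1c(C)cc(O)c(Cc2c(O)cc(O)c(Cc3c(O)cc(C)c(Oc4c(C=O)c(O)cc(C)c4C(=O)OC)c3O)c2C)c1O | target

**Step count**

Total step count: 13. Longest linear sequence: 13 steps (orcinol through steps 1 to 13; step 4 also consumes 3 from step 1).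

**Steps most likely to fail**

Step 12. The deprotonation may be slow or misdirected. C5–H lies in the cleft between the carbonate and the ring B ether and is shielded by ring B, so the amide base may instead deprotonate the C2 methyl group next to the ester (lateral magnesiation) or C3, and the ortho-magnesiated carbonate may undergo acyl migration from oxygen to carbon. The fallback replaces C–H deprotonation by halogen–magnesium exchange; it sets out from 17 and comes back at 21. Phenoxide-selective iodination of 17 (I2, morpholine, CH2Cl2/MeOH) should iodinate both positions ortho to each ring A phenol and leave the aryl ether rings alone, giving the ring A tetraiodide F1. After deprotonation of the phenols with MeMgCl, iodine–magnesium exchange with iPrMgCl·LiCl at −30 °C should take place first at the C5 iodine, whose carbanion is flanked by two oxygen atoms and whose removal relieves the most strain, giving the C5-magnesiated bis(phenoxide) F2; DMF then gives the 3-iodo bis(salicylaldehyde) F3. Transfer hydrodeiodination of F3 (Pd(OAc)2, PPh3, HCO2H, Et3N, DMF, 60 °C, through zerovalent palladium) removes the C3 iodine and gives 21.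

Step 8. The substitution may stall, because the fluoride is activated by a single ester and the phenoxides are flanked on both sides; at the temperature needed, phenoxide may attack the ester methyl group (O-demethylation) or be oxidised by traces of air. The fallback uses a better activating group and adjusts the oxidation state afterwards; it sets out from 12 and comes back at 14. SNAr of 12 with 2-fluoro-6-methylbenzaldehyde (K2CO3, DMF, 110 °C) should give the bis(2-formyl-3-methylphenyl) ether F4. Pinnick oxidation (NaClO2, NaH2PO4, large excess of 2-methyl-2-butene, t-BuOH/H2O) gives the diacid F5, and alkylation of the hindered carboxylates (MeI, K2CO3, DMF) gives 14.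

Step 6. Site control may be lost on the trimer: attack at the ring C C–H, a second formylation, or acid-induced cleavage of the electron-rich diarylmethane links would all lower the return of 10. The fallback fixes the ring B oxygen before the rings are joined; it sets out from 3 (with 6 as partner) and comes back at 12. Vilsmeier–Haack formylation of 3 (POCl3, DMF) gives 2,4-diisopropoxy-6-methylbenzaldehyde F6. Oxidation with mCPBA gives the aryl formate F7, and methanolysis (K2CO3, MeOH) gives 2,4-diisopropoxy-6-methylphenol F8. Benzylation (BnBr, K2CO3, DMF) gives the benzyl ether F9. Lithiation between the two isopropoxy groups (n-BuLi, THF, 0 °C) gives the aryllithium F10, which adds twice to 6 to give the bis-carbinol F11. Ionic hydrogenation (Et3SiH, CF3CO2H) gives the bis(benzyl ether) trimer F12, and hydrogenolysis (H2, palladium on carbon, EtOAc) gives 12.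

**Further compounds**

F1 | step 12 | ring A tetraiodide: 17 with iodine at C3 and C5 of each ring A | COC(=O)c1c(C)c(I)c(O)c(I)c1Oc1c(C)cc(OC(C)C)c(Cc2c(OC(C)C)cc(OC(C)C)c(Cc3c(OC(C)C)cc(C)c(Oc4c(I)c(O)c(I)c(C)c4C(=O)OC)c3OC(C)C)c2C)c1OC(C)C
F2 | step 12 | C5-magnesiated bis(chloromagnesium phenoxide) of F1, formed in the flask | COC(=O)c1c(C)c(I)c(O[Mg]Cl)c([Mg]Cl)c1Oc1c(C)cc(OC(C)C)c(Cc2c(OC(C)C)cc(OC(C)C)c(Cc3c(OC(C)C)cc(C)c(Oc4c([Mg]Cl)c(O[Mg]Cl)c(I)c(C)c4C(=O)OC)c3OC(C)C)c2C)c1OC(C)C
F3 | step 12 | 3-iodo bis(salicylaldehyde): 21 with iodine at C3 of each ring A | COC(=O)c1c(C)c(I)c(O)c(C=O)c1Oc1c(C)cc(OC(C)C)c(Cc2c(OC(C)C)cc(OC(C)C)c(Cc3c(OC(C)C)cc(C)c(Oc4c(C=O)c(O)c(I)c(C)c4C(=O)OC)c3OC(C)C)c2C)c1OC(C)C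
F4 | step 8 | bis(2-formyl-3-methylphenyl) ether of 12 | O=Cc1c(C)cccc1Oc1c(C)cc(OC(C)C)c(Cc2c(OC(C)C)cc(OC(C)C)c(Cc3c(OC(C)C)cc(C)c(Oc4cccc(C)c4C=O)c3OC(C)C)c2C)c1OC(C)C
F5 | step 8 | diacid corresponding to 14 | OC(=O)c1c(C)cccc1Oc1c(C)cc(OC(C)C)c(Cc2c(OC(C)C)cc(OC(C)C)c(Cc3c(OC(C)C)cc(C)c(Oc4cccc(C)c4C(=O)O)c3OC(C)C)c2C)c1OC(C)C
F6 | step 6 | 2,4-diisopropoxy-6-methylbenzaldehyde | O=Cc1c(C)cc(OC(C)C)cc1OC(C)C
F7 | step 6 | 2,4-diisopropoxy-6-methylphenyl formate, formed in the flask | O=COc1c(C)cc(OC(C)C)cc1OC(C)C
F8 | step 6 | 2,4-diisopropoxy-6-methylphenol | Oc1c(C)cc(OC(C)C)cc1OC(C)C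
F9 | step 6 | 2-(benzyloxy)-1,5-diisopropoxy-3-methylbenzene | Cc1cc(OC(C)C)cc(OC(C)C)c1OCc1ccccc1
F10 | step 6 | [3-(benzyloxy)-2,6-diisopropoxy-4-methylphenyl]lithium, formed in the flask | [Li]c1c(OC(C)C)cc(C)c(OCc2ccccc2)c1OC(C)C
F11 | step 6 | (4,6-diisopropoxy-2-methyl-1,3-phenylene)bis{[3-(benzyloxy)-2,6-diisopropoxy-4-methylphenyl]methanol}, diastereomer mixture | OC(c1c(OC(C)C)c(OCc2ccccc2)c(C)cc1OC(C)C)c1c(C)c(C(O)c2c(OC(C)C)c(OCc3ccccc3)c(C)cc2OC(C)C)c(OC(C)C)cc1OC(C)C
F12 | step 6 | bis(benzyl ether) of 12 | Cc1c(Cc2c(OC(C)C)c(OCc3ccccc3)c(C)cc2OC(C)C)c(OC(C)C)cc(OC(C)C)c1Cc1c(OC(C)C)c(OCc2ccccc2)c(C)cc1OC(C)C
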